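## Retrosynthetic overview
1. C8 and C8′ (both R) come in (−)-secoisolariciresinol 1, the only chiral input. Its C2 symmetry keeps the two guaiacyl rings equivalent until one phenol is capped.
2. A traceless O–CH2–O–C(=O) strap is made from acrylic acid 2 and chloromethyl chlorosulfate 3 (→ chloromethyl acrylate 4). It is hung on one phenol of 1 (→ 5) and grown into the ferulate 7 by cross-metathesis with isoeugenol 6.
3. Key disconnection C8″–C5′ plus C7″–O4′: anodic intramolecular 8–5′ coupling of 7 through quinone methide 8 gives 9. The 16-membered macrocycle forms first and the dihydrobenzofuran second, in the same pot.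
4. The last disconnection is the strap. LiAlH4 turns its carbonyl carbon into C9″H2OH, frees the ring A phenol and opens the macrocycle to the target 10.

Assumption: 1 is bought as the single (8R,8′R) enantiomer (a natural lignan, also obtained in bulk from spruce-knot hydroxymatairesinol). Locants: ring A = C1–C6 with C7–C9; ring B = C1′–C6′ with C7′–C9′; ferulate unit = C1″–C9″.

## Route

Step 1
Reactants: 2 acrylic acid; 3 chloromethyl chlorosulfate
Product: 4 chloromethyl acrylate
Conditions: NaHCO3 (4 equiv), n-Bu4NHSO4 (10 mol %), BHT (trace), CH2Cl2–H2O 1:1, 0 °C → rt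
Reagents that add atoms: chloromethyl chlorosulfate (3), ClCOS(=O)(=O)Cl
Why: Phase-transfer SN2 O-alkylation of the carboxylate at the CH2 of 3, where chlorosulfate leaves far faster than chloride (the standard chloromethyl ester synthesis); no stereocentre is involved.

Step 2
Reactants: 1 (−)-secoisolariciresinol (2 equiv); 4 chloromethyl acrylate (1 equiv)
Product: 5 mono-O4-(acryloyloxymethyl) ether of 1
Conditions: Cs2CO3 (1.0 equiv), DMF, 0 °C, 3 h; excess 1 recovered by chromatography
Reagents that add atoms: chloromethyl acrylate (4), C=CC(=O)OCCl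
Why: Williamson-type SN2 etherification in which carbonate deprotonates only a phenol, so the phenoxide and not the primary alcohols attacks the α-acyloxy chloride (as in acyloxymethyl ether formation of phenols); C2 symmetry allows only one mono-ether, excess 1 limits bis-alkylation, and C8/C8′ are untouched.

Step 3
Reactants: 5 mono-O4-(acryloyloxymethyl) ether of 1; 6 (E)-isoeugenol (3 equiv)
Product: 7 mono-O4-[(E)-feruloyloxymethyl] ether of 1
Conditions: Hoveyda–Grubbs II (5 mol %), CH2Cl2, 40 °C, N2 sparge, 12 h
Reagents that add atoms: (E)-isoeugenol (6), C/C=C/c1ccc(O)c(OC)c1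
Why: Olefin cross-metathesis of an electron-poor acrylate with a styrenyl olefin is selective for the E-cinnamate, tolerates free phenols and alcohols under neutral conditions, and is driven by loss of propene; no stereocentre is affected.

Step 4
Reactants: 7 mono-O4-[(E)-feruloyloxymethyl] ether of 1
Product: 9 strapped (2S,3S)-trans-dihydrobenzofuran macrocycle, via quinone methide 8 (not isolated)
Conditions: undivided cell, RVC anode / Pt cathode, 0.1 M n-Bu4NPF6, CH2Cl2–HFIP 4:1, 2,6-lutidine (2 equiv), 7 fed by syringe pump to ≤1 mM, 0 °C, +0.9 V vs Ag/AgCl, stop at 2.0 F/mol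
Reagents that add atoms: none
Why: Proposed new method: two proton-coupled one-electron oxidations hit only the ring B guaiacol and the ferulate phenol (both about 0.4 V easier to oxidise than the acetal-capped ring A or the alcohols), and the tethered phenoxyl pair joins C8″ to C5′ as in the known anodic or Ag2O 8–5′ dehydrodimerisation of ferulates and isoeugenol, rearomatises to 8 and closes by 5-exo oxa-Michael addition of O4′ anti to the ester (trans, C7″ S); new are the intramolecular cross-coupling that closes a 16-membered [4.5]metaparacyclophane and the setting of C8″ by the bought centres, because a hand-built torsional model predicts that the (8R,8′R) spacer closes the ring in its favoured gauche(+) C7–C8–C8′–C7′ rotamer with ring B anti to C8, H8′ under the strap and both CH2OH groups outside, which places strap and ester carbon on the ring B face from which C1′→C6′ runs clockwise (8″S in 9, 8″R after reduction), whereas the other face needs the three-gauche rotamer with C9′H2OH pointing into the ring; closest known types are anodic phenol–styrene [3+2] and phenol–phenol couplings in HFIP and macrocyclising anodic phenol couplings.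

Step 5
Reactants: 9 strapped (2S,3S)-trans-dihydrobenzofuran macrocycle
Product: 10 target (7″S,8″R,8R,8′R)
Conditions: LiAlH4 (6 equiv), THF, −20 → 0 °C, 1 h; H2O quench
Reagents that add atoms: none
Why: Ester reduction with LiAlH4 gives C9″H2OH and the hemiacetal ArO–CH2–O⁻, which collapses to the ring A phenoxide and formaldehyde (reduced at once to methanol); cold hydride delivery outruns enolisation, as in the known reduction of dehydrodiferulates, so C8″ and C7″ keep their configuration (C8″ changes descriptor S→R only through CIP priorities).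

## Compound list
1 | (−)-secoisolariciresinol, (2R,3R)-2,3-bis(4-hydroxy-3-methoxybenzyl)butane-1,4-diol | COc1cc(C[C@@H](CO)[C@H](CO)Cc2ccc(O)c(OC)c2)ccc1O | starting material
2 | acrylic acid | C=CC(=O)O | starting material
3 | chloromethyl chlorosulfate | ClCOS(=O)(=O)Cl | starting material
4 | chloromethyl acrylate | C=CC(=O)OCCl | intermediate
5 | {4-[(2R,3R)-4-hydroxy-2-(hydroxymethyl)-3-(4-hydroxy-3-methoxybenzyl)butyl]-2-methoxyphenoxy}methyl acrylate | COc1cc(C[C@@H](CO)[C@H](CO)Cc2ccc(O)c(OC)c2)ccc1OCOC(=O)C=C | intermediate
6 | (E)-isoeugenol | C/C=C/c1ccc(O)c(OC)c1 | starting material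
7 | same aryloxymethyl ester as 5 but of (E)-ferulic acid; ring B and ferulate phenols free | COc1cc(C[C@@H](CO)[C@H](CO)Cc2ccc(O)c(OC)c2)ccc1OCOC(=O)/C=C/c1ccc(O)c(OC)c1 | intermediate
8 | 16-membered macrocycle with the C8″(R)–C5′ bond made, ring B phenol free, ferulate ring as p-quinone methide (C7″=C1″) | COc1cc(C[C@@H](CO)[C@H](CO)Cc2cc(OC)c(O)c(c2)[C@H](C(=O)OCO4)C=C2C=CC(=O)C(OC)=C2)ccc14 | intermediate (not isolated)
9 | (2S,3S)-trans-2-(4-hydroxy-3-methoxyphenyl)-7-methoxy-2,3-dihydrobenzofuran-3-carboxylate; its ester O–CH2–O strap ends on O4 of ring A and its C5 carries the (8R,8′R) spacer (16-membered ring) | COc1cc(C[C@@H](CO)[C@H](CO)Cc2cc(OC)c3c(c2)[C@H](C(=O)OCO4)[C@@H](c2ccc(O)c(OC)c2)O3)ccc14 | intermediate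
10 | CNP0256425.1, (8R,8′R)-secoisolariciresinol 8″–5′/7″–O–4′-linked to a coniferyl alcohol unit, (7″S,8″R)-trans | COc1cc(C[C@@H](CO)[C@H](CO)Cc2cc(OC)c3c(c2)[C@H](CO)[C@@H](c2ccc(O)c(OC)c2)O3)ccc1O | target

Total step count: 5.
Longest linear sequence: 5 (2 → 4 → 5 → 7 → 9 → 10); 4 steps from 1.

## Steps most likely to fail

**Step 4 (the proposed new step).**
- Risks are oligomerisation, 8–O–4′ instead of 8–5′ closure, and over-oxidation of the free phenol of 9.
- The C–C bond forms irreversibly, so the facial bias may be weaker than the product-like model suggests, or even opposite in sense.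
- The fallback uses known chemistry, sets out from 1 and comes back at 10, dropping the strap. Coniferyl alcohol is added slowly to 1 (3 equiv) and Ag2O in acetone–CH2Cl2, the classical intermolecular 8–5′ cross-coupling.
- It gives only trans-dihydrobenzofurans, as a roughly 1:1 mixture of 10 and the (7″R,8″S) diastereomer of the target F1. The two are diastereomers because of the bought centres and are separated by preparative HPLC.

**Step 2.**
- Risks are phenoxide attack at the acryloyl carbonyl, oxa-Michael addition to the acrylate, and bis-alkylation.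
- The fallback sets out from 1 and comes back at 7. It attaches the whole strap at once, so no acrylate and no metathesis are needed.
- Ferulic acid is bis-silylated (TIPSCl, imidazole) to triisopropylsilyl 4-O-TIPS-ferulate F2. K2CO3 in aqueous MeOH cleaves the silyl ester to 4-O-TIPS-ferulic acid F3.
- 3 under the step 1 conditions gives chloromethyl 4-O-TIPS-ferulate F4. This alkylates 1 (Cs2CO3, DMF) to the 4″-O-TIPS ether of 7 F5, and Et3N·3HF in THF releases 7.

**Step 3.**
- Risks are catalyst poisoning by the phenolic styrene, isoeugenol self-metathesis, and loss of the acylal.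
- The fallback sets out from 5 and comes back at 7. It forms the aryl–vinyl bond instead of exchanging alkenes: Heck arylation of the acrylate 5 with bought 4-iodo-2-methoxyphenol (Pd(OAc)2, P(o-tol)3, Et3N, MeCN, 60 °C) gives the E-ferulate 7 directly.

## Further compounds
F1 | step 4 | (7″R,8″S,8R,8′R) diastereomer of the target | COc1cc(C[C@@H](CO)[C@H](CO)Cc2cc(OC)c3c(c2)[C@@H](CO)[C@H](c2ccc(O)c(OC)c2)O3)ccc1O
F2 | step 2 | triisopropylsilyl (E)-3-methoxy-4-(triisopropylsilyloxy)cinnamate | COc1cc(/C=C/C(=O)O[Si](C(C)C)(C(C)C)C(C)C)ccc1O[Si](C(C)C)(C(C)C)C(C)C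
F3 | step 2 | (E)-3-methoxy-4-(triisopropylsilyloxy)cinnamic acid | COc1cc(/C=C/C(=O)O)ccc1O[Si](C(C)C)(C(C)C)C(C)C
F4 | step 2 | chloromethyl (E)-3-methoxy-4-(triisopropylsilyloxy)cinnamate | COc1cc(/C=C/C(=O)OCCl)ccc1O[Si](C(C)C)(C(C)C)C(C)C
F5 | step 2 | 4″-O-triisopropylsilyl ether of 7 | COc1cc(C[C@@H](CO)[C@H](CO)Cc2ccc(O)c(OC)c2)ccc1OCOC(=O)/C=C/c1ccc(O[Si](C(C)C)(C(C)C)C(C)C)c(OC)c1
F0 | step 3 | none | none
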